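**Retrosynthetic overview**

1. The target is cut to epoxy aldehyde 29 and phosphonoacetate 30: C3=C4 comes from a Z-selective olefination of the C4 aldehyde, and O1–C6 from 6-exo opening of a temporary cis-C6/C7 epoxide by the enoate carbonyl oxygen; the same acid frees the Ca acid and the Ce lactol.
2. Enabling feature: C6–O and C7–OH are vicinal and syn (threo), which is the pattern left by anti opening of a cis-epoxide, and C6 lies δ to the C2 carbonyl across the Z-C3=C4 alkene, so O1 reaches C6 but not C7. At Ce a CO2H and a CH2CHO arm are geminal and close by themselves to the spiro γ-lactol.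
3. Side chain and butenolide: the epoxide comes from ligand-controlled vanadium-catalysed epoxidation of a Z-homoallylic alcohol (Wittig on Cc–CHO); the butenolide comes from the Ca acetic acid arm by dianion opening of (S)-1,2-epoxyoctane, lactonisation and selenoxide elimination.
4. Core: both quaternary carbons Ca/Ce are made cis in one dianion annulation of a cyclopentane-1,2-diester with (Z)-1,4-dichlorobut-2-ene (the cyclohexene is a masked pair of CH2CHO arms). The meso anhydride is desymmetrised by alkaloid-mediated alcoholysis, and after ozonolysis the free Ce acid captures its own arm, which tells the two arms apart.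
5. Ring order: cyclopentane (Pd-TMM [3+2]) → cyclohexene (temporary) → anhydride (temporary) → spiro lactone (as methyl pseudo-ester) → butenolide → epoxide (temporary) → dihydropyranone.

Key step: step 17

Locants used below: cyclopentane Ca (carries CO2H and the butenolide), Cb, Cc (carries the side chain), Cd, Ce (spiro carbon); side chain C7 (carbinol); pyranone O1, C2–C6; butenolide C2′–C5′.

Assumption: the lactol carbon is an equilibrating hemiacetal centre; the route delivers it under thermodynamic control and the configuration written for the target is taken as the resting one.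

**Route**

Step 1
Reactants: 1 di-tert-butyl fumarate; 2 2-[(trimethylsilyl)methyl]prop-2-en-1-yl acetate
Product: 3 di-tert-butyl trans-4-methylidenecyclopentane-1,2-dicarboxylate (racemic)
Conditions: Pd(OAc)2 (5 mol %), P(Oi-Pr)3 (30 mol %), THF, reflux
Reagents that add atoms: none
Why: Pd-catalysed trimethylenemethane [3+2] cycloaddition to an electron-poor alkene; the trans ester relationship is irrelevant later because both α-centres are re-formed in step 4.

Step 2
Reactants: 3 di-tert-butyl trans-4-methylidenecyclopentane-1,2-dicarboxylate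
Product: 5 di-tert-butyl trans-4-(hydroxymethyl)cyclopentane-1,2-dicarboxylate, via alkylborane 4 (not isolated)
Conditions: 9-BBN, THF, 0 °C → rt; then NaOH, H2O2, 0 °C
Reagents that add atoms: hydrogen peroxide, OO
Why: anti-Markovnikov hydroboration–oxidation of the 1,1-disubstituted alkene; C4 lies on the C2 axis of the trans diester, so no new stereocentre arises.

Step 3
Reactants: 5 di-tert-butyl trans-4-(hydroxymethyl)cyclopentane-1,2-dicarboxylate
Product: 6 di-tert-butyl trans-4-{[(tert-butyldiphenylsilyl)oxy]methyl}cyclopentane-1,2-dicarboxylate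
Conditions: TBDPSCl, imidazole, DMF, rt
Reagents that add atoms: tert-butyl(chloro)diphenylsilane, CC(C)(C)[Si](Cl)(c1ccccc1)c1ccccc1
Why: standard silylation of the primary alcohol; TBDPS is chosen because it should withstand LDA and the TFA of step 5.

Step 4
Reactants: 6 TBDPS-protected trans diester; 7 (Z)-1,4-dichlorobut-2-ene
Product: 9 meso bicyclic diester, via dilithium bis-enolate 8 (not isolated)
Conditions: LDA (2.3 equiv), THF/DMPU, −78 → 0 °C; then 7, −78 °C → rt
Reagents that add atoms: none
Why: double C-alkylation of a vicinal diester bis-enolate with a 1,4-dihalide; the first SN2 alkylation is expected to occur anti to the bulky CH2OTBDPS group on the nearly planar dienolate and the ring-closing 6-exo-tet alkylation must use the same face, so the new quaternary centres Ca and Ce carry cis esters that are cis to the side chain.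

Step 5
Reactants: 9 meso bicyclic diester
Product: 11 meso anhydride, via diacid 10 (not isolated)
Conditions: TFA/CH2Cl2 (1:3), 0 °C → rt; then Ac2O, 60 °C
Reagents that add atoms: none
Why: acidolysis of the tert-butyl esters and dehydration of the cis-1,2-diacid to the five-membered anhydride, favoured by the two quaternary carbons; the TBDPS ether should tolerate TFA/CH2Cl2.

Step 6
Reactants: 11 meso anhydride; 12 4-methoxybenzyl alcohol
Product: 13 mono-PMB ester (PMB ester on Ca, free acid on Ce)
Conditions: quinidine or quinine (1.1 equiv; the one that delivers 13), 12 (3 equiv), toluene, −40 → −20 °C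
Reagents that add atoms: none
Why: cinchona alkaloid-mediated enantiotopos-selective alcoholysis of a meso succinic anhydride (general-base delivery of the alcohol to one carbonyl); this one event makes Ca, Cc and Ce stereogenic, the alkaloid being chosen to place the ester on Ca (the two alkaloids should give mirror-image products).

Step 7
Reactants: 13 mono-PMB ester
Product: 16 Ca-aldehyde methyl pseudo-ester, via lactol aldehyde 14 (not isolated), via bis-acetal 15 (not isolated)
Conditions: O3, CH2Cl2/MeOH, −78 °C; Me2S; then TsOH·H2O (cat.), MeOH, rt; then 1 M HCl, THF, 0 °C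
Reagents that add atoms: ozone, [O-][O+]=O; methanol, CO
Why: ozonolysis of the only alkene gives two CH2CHO arms, the Ce acid traps its own geminal arm as the five-membered pseudo-acid (5-exo-trig, gem-disubstitution), acidic methanol fixes it as the methyl pseudo-ester and dilute aqueous acid then hydrolyses only the ordinary dimethyl acetal on the Ca arm; the acetal carbon forms as a mixture of epimers that converges in step 17.

Step 8
Reactants: 16 Ca-aldehyde methyl pseudo-ester
Product: 17 Ca-acetic acid
Conditions: NaClO2, NaH2PO4, 2-methyl-2-butene, t-BuOH/H2O, rt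
Reagents that add atoms: sodium chlorite, [Na+].[O-]Cl=O
Why: Pinnick oxidation of the aldehyde to the acid under weakly acidic conditions that leave the PMB ester, pseudo-ester and silyl ether untouched.

Step 9
Reactants: 17 Ca-acetic acid; 18 (S)-1,2-epoxyoctane
Product: 20 γ-lactone, via hydroxy acid 19 (not isolated)
Conditions: LDA (2.2 equiv), THF/DMPU, −78 → 0 °C; 18, 0 °C → rt; aq. HCl; then TsOH (cat.), CH2Cl2, rt
Reagents that add atoms: none
Why: the α-lithiated lithium carboxylate (acid dianion) opens the terminal epoxide at CH2 (SN2), so the C5′ configuration is bought with 18 and untouched, and acid closes the γ-lactone; the new C3′ centre forms as a mixture and is erased in step 13.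

Step 10
Reactants: 20 γ-lactone
Product: 21 primary alcohol (Cc–CH2OH)
Conditions: HF·pyridine, THF/pyridine, 0 °C → rt
Reagents that add atoms: none
Why: fluoride cleavage of the silyl ether under acidic buffering, which avoids alkoxide-induced translactonisation onto the cis Ca ester.

Step 11
Reactants: 21 primary alcohol
Product: 22 aldehyde (Cc–CHO)
Conditions: Dess–Martin periodinane, NaHCO3, CH2Cl2, 0 °C → rt
Reagents that add atoms: none
Why: Dess–Martin oxidation under buffered, non-epimerising conditions; the formyl group already sits on the less encumbered carboxylate face, so the Cc configuration should hold.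

Step 12
Reactants: 22 aldehyde; 23 {3-[(tert-butyldimethylsilyl)oxy]propyl}triphenylphosphonium bromide
Product: 24 Z-alkene
Conditions: 23, NaHMDS, THF, 0 °C; then 22, −78 °C → rt
Reagents that add atoms: none
Why: salt-free Wittig reaction of a non-stabilised ylide should give the Z-C6=C7 alkene under kinetic control; the still saturated lactone and the hindered esters tolerate the ylide at −78 °C.

Step 13
Reactants: 24 Z-alkene
Product: 26 butenolide, via selenide 25 (not isolated)
Conditions: LDA, THF, −78 °C; PhSeBr (1.0 equiv); then NaIO4, NaHCO3, MeOH/THF/H2O, rt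
Reagents that add atoms: none
Why: α-selenenylation of the lactone enolate (the only enolisable position) and selenoxide syn-elimination, which can only go into the ring because Ca bears no hydrogen, giving the endocyclic butenolide without touching C5′.

Step 14
Reactants: 26 butenolide
Product: 27 Z-homoallylic alcohol
Conditions: HF·pyridine, THF/pyridine, 0 °C
Reagents that add atoms: none
Why: HF·pyridine removes the primary TBS ether under acidic conditions that spare the base-sensitive butenolide.

Step 15
Reactants: 27 Z-homoallylic alcohol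
Product: 28 (6R,7S)-cis-epoxy alcohol
Conditions: VO(Oi-Pr)3 (2 mol %), chiral C2-symmetric bis-hydroxamic acid ligand (4 mol %), cumene hydroperoxide, toluene, 0 °C → rt
Reagents that add atoms: cumene hydroperoxide, CC(C)(OO)c1ccccc1
Why: vanadium/bis-hydroxamic acid-catalysed asymmetric epoxidation of a Z-homoallylic alcohol: the alkoxide-bound vanadium peroxide delivers oxygen only to the C6=C7 alkene, the cis geometry is retained and the ligand enantiomer is chosen to give the (6R,7S) epoxide (reagent control, since the pseudo-symmetric ring offers no bias).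

Step 16
Reactants: 28 (6R,7S)-cis-epoxy alcohol
Product: 29 (6R,7S)-cis-epoxy aldehyde
Conditions: Dess–Martin periodinane, NaHCO3, CH2Cl2, 0 °C; used crude at once
Reagents that add atoms: none
Why: buffered Dess–Martin oxidation gives the β,γ-epoxy aldehyde, which is used immediately without chromatography to avoid β-elimination.

Step 17
Reactants: 29 (6R,7S)-cis-epoxy aldehyde; 30 methyl 2-[bis(2,2,2-trifluoroethoxy)phosphoryl]acetate
Product: 32 target, via Z-enoate 31 (not isolated)
Conditions: 30, KHMDS, 18-crown-6, THF, −78 °C; then TFA/H2O (9:1), 0 °C → rt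
Reagents that add atoms: water, O
Why: Still–Gennari olefination of the C4 aldehyde with the potassium anion of 30 forms the Z-C3=C4 bond under kinetic control. On acidification the ester carbonyl oxygen of 31 attacks the protonated epoxide at C6 in a 6-exo-tet closure with inversion, and the resulting methoxy-dioxocarbenium ion is hydrolysed to the δ-lactone; the closest known reaction type is Z-selective Horner–Wadsworth–Emmons olefination followed by acid-mediated lactonisation of an epoxy ester to a hydroxy lactone. C6 (S) is set stereospecifically by inversion of the (6R) epoxide carbon and C7 (S) keeps the epoxide C–O bond, so both are relayed from the catalyst-set epoxide. The same acid cleaves the PMB ester to the Ca acid and exchanges OMe for OH on the spiro lactone ring, which is already present as the pseudo-ester, with the hemiacetal carbon settling under thermodynamic control. The step needs Z geometry (only the Z-enoate can reach C6), 6-exo attack at C6 rather than 7-endo attack at C7 or external hydrolysis, and no β-elimination of the epoxy aldehyde. These are secured by the trifluoroethyl phosphonate, by the two-carbon C4–C5 spacer held by the cis alkene, and by the weakly basic pre-formed phosphonate anion at −78 °C.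

**Compound list**

1 | di-tert-butyl fumarate | CC(C)(C)OC(=O)/C=C/C(=O)OC(C)(C)C | starting material
2 | 2-[(trimethylsilyl)methyl]prop-2-en-1-yl acetate | CC(=O)OCC(=C)C[Si](C)(C)C | starting material
3 | di-tert-butyl trans-4-methylidenecyclopentane-1,2-dicarboxylate (racemic, one enantiomer drawn) | C=C1C[C@@H](C(=O)OC(C)(C)C)[C@H](C(=O)OC(C)(C)C)C1 | intermediate
4 | 9-{[trans-3,4-bis(tert-butoxycarbonyl)cyclopentyl]methyl}-9-borabicyclo[3.3.1]nonane | C1(CB2C3CCCC2CCC3)C[C@@H](C(=O)OC(C)(C)C)[C@H](C(=O)OC(C)(C)C)C1 | intermediate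
5 | di-tert-butyl trans-4-(hydroxymethyl)cyclopentane-1,2-dicarboxylate (racemic, C4 not stereogenic) | OCC1C[C@@H](C(=O)OC(C)(C)C)[C@H](C(=O)OC(C)(C)C)C1 | intermediate
6 | di-tert-butyl trans-4-{[(tert-butyldiphenylsilyl)oxy]methyl}cyclopentane-1,2-dicarboxylate (racemic) | CC(C)(C)[Si](OCC1C[C@@H](C(=O)OC(C)(C)C)[C@H](C(=O)OC(C)(C)C)C1)(c1ccccc1)c1ccccc1 | intermediate
7 | (Z)-1,4-dichlorobut-2-ene | ClC/C=C\CCl | starting material
8 | dilithium 1,2-bis-enolate of 6 | [Li+].[Li+].CC(C)(C)OC([O-])=C1CC(CO[Si](c2ccccc2)(c2ccccc2)C(C)(C)C)CC1=C([O-])OC(C)(C)C | intermediate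
9 | meso di-tert-butyl 2-{[(tert-butyldiphenylsilyl)oxy]methyl}-2,3,3a,4,7,7a-hexahydro-1H-indene-3a,7a-dicarboxylate; cis ring fusion, both esters cis to the silyloxymethyl group | C1=CC[C@]2(C(=O)OC(C)(C)C)C[C@@H](CO[Si](c3ccccc3)(c3ccccc3)C(C)(C)C)C[C@]2(C(=O)OC(C)(C)C)C1 | intermediate
10 | meso 3a,7a-dicarboxylic acid corresponding to 9 | C1=CC[C@]2(C(=O)O)C[C@@H](CO[Si](c3ccccc3)(c3ccccc3)C(C)(C)C)C[C@]2(C(=O)O)C1 | intermediate
11 | meso cyclic anhydride of 10 (anhydride, cyclopentane and cyclohexene share the Ca–Ce bond; CH2OTBDPS cis to the anhydride) | C1=CC[C@]23C[C@@H](CO[Si](c4ccccc4)(c4ccccc4)C(C)(C)C)C[C@@]2(C1)C(=O)OC3=O | intermediate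
12 | 4-methoxybenzyl alcohol | COc1ccc(CO)cc1 | starting material
13 | hemiester of 10: 4-methoxybenzyl ester on Ca, free acid on Ce, single enantiomer | C1=CC[C@]2(C(=O)OCc3ccc(OC)cc3)C[C@@H](CO[Si](c3ccccc3)(c3ccccc3)C(C)(C)C)C[C@]2(C(=O)O)C1 | intermediate
14 | cyclopentane with Ca(CO2PMB)(CH2CHO), Cc–CH2OTBDPS cis to both carbonyl groups, Ce spiro-fused as α-carbon of a 5-hydroxy-γ-butyrolactone (lactol epimers) | O=CC[C@]2(C(=O)OCc3ccc(OC)cc3)C[C@@H](CO[Si](c3ccccc3)(c3ccccc3)C(C)(C)C)C[C@]23CC(O)OC3=O | intermediate
15 | as 14 with Ca arm CH2CH(OMe)2 and lactol OMe (acetal epimers) | COC(OC)C[C@]2(C(=O)OCc3ccc(OC)cc3)C[C@@H](CO[Si](c3ccccc3)(c3ccccc3)C(C)(C)C)C[C@]23CC(OC)OC3=O | intermediate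
16 | as 14 with lactol OH replaced by OMe (methyl pseudo-ester, acetal epimers) | O=CC[C@]2(C(=O)OCc3ccc(OC)cc3)C[C@@H](CO[Si](c3ccccc3)(c3ccccc3)C(C)(C)C)C[C@]23CC(OC)OC3=O | intermediate
17 | as 16 with the Ca arm oxidised to CH2CO2H | OC(=O)C[C@]2(C(=O)OCc3ccc(OC)cc3)C[C@@H](CO[Si](c3ccccc3)(c3ccccc3)C(C)(C)C)C[C@]23CC(OC)OC3=O | intermediate
18 | (S)-1,2-epoxyoctane [(S)-2-hexyloxirane] | CCCCCC[C@H]1CO1 | starting material
19 | γ-hydroxy acid Ca–CH(CO2H)–CH2–CH(OH)–hexyl with (S)-carbinol (epimers at the α-carbon) | CCCCCC[C@H](O)CC(C(=O)O)[C@]2(C(=O)OCc3ccc(OC)cc3)C[C@@H](CO[Si](c3ccccc3)(c3ccccc3)C(C)(C)C)C[C@]23CC(OC)OC3=O | intermediate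
20 | (5′S)-5′-hexyl-γ-butyrolactone bound to Ca through C3′ (C3′ epimers); otherwise as 17 | CCCCCC[C@H]1CC([C@]2(C(=O)OCc3ccc(OC)cc3)C[C@@H](CO[Si](c3ccccc3)(c3ccccc3)C(C)(C)C)C[C@]23CC(OC)OC3=O)C(=O)O1 | intermediate
21 | 20 with Cc–CH2OH | CCCCCC[C@H]1CC([C@]2(C(=O)OCc3ccc(OC)cc3)C[C@@H](CO)C[C@]23CC(OC)OC3=O)C(=O)O1 | intermediate
22 | 20 with Cc–CHO | CCCCCC[C@H]1CC([C@]2(C(=O)OCc3ccc(OC)cc3)C[C@@H](C=O)C[C@]23CC(OC)OC3=O)C(=O)O1 | intermediate
23 | {3-[(tert-butyldimethylsilyl)oxy]propyl}triphenylphosphonium bromide | [Br-].CC(C)(C)[Si](C)(C)OCCC[P+](c1ccccc1)(c1ccccc1)c1ccccc1 | starting material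
24 | Wittig product: Cc–(Z)-CH=CH–CH2CH2OTBS | CCCCCC[C@H]1CC([C@]2(C(=O)OCc3ccc(OC)cc3)C[C@@H](/C=C\CCO[Si](C)(C)C(C)(C)C)C[C@]23CC(OC)OC3=O)C(=O)O1 | intermediate
25 | 24 with a phenylselanyl group on C3′ | CCCCCC[C@H]1CC([Se]c4ccccc4)([C@]2(C(=O)OCc3ccc(OC)cc3)C[C@@H](/C=C\CCO[Si](C)(C)C(C)(C)C)C[C@]23CC(OC)OC3=O)C(=O)O1 | intermediate
26 | 24 with the lactone dehydrogenated to the (5′S)-5′-hexylfuran-2(5H)-one bound through C3′ | CCCCCC[C@H]1C=C([C@]2(C(=O)OCc3ccc(OC)cc3)C[C@@H](/C=C\CCO[Si](C)(C)C(C)(C)C)C[C@]23CC(OC)OC3=O)C(=O)O1 | intermediate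
27 | 26 with free primary OH: Cc–(Z)-CH=CH–CH2CH2OH | CCCCCC[C@H]1C=C([C@]2(C(=O)OCc3ccc(OC)cc3)C[C@@H](/C=C\CCO)C[C@]23CC(OC)OC3=O)C(=O)O1 | intermediate
28 | (6R,7S)-cis-epoxide of 27 | CCCCCC[C@H]1C=C([C@]2(C(=O)OCc3ccc(OC)cc3)C[C@@H]([C@@H]4O[C@@H]4CCO)C[C@]23CC(OC)OC3=O)C(=O)O1 | intermediate
29 | aldehyde from 28: Cc–[(6R,7S)-cis-oxirane]–CH2CHO | CCCCCC[C@H]1C=C([C@]2(C(=O)OCc3ccc(OC)cc3)C[C@@H]([C@@H]4O[C@@H]4CC=O)C[C@]23CC(OC)OC3=O)C(=O)O1 | intermediate
30 | methyl 2-[bis(2,2,2-trifluoroethoxy)phosphoryl]acetate | COC(=O)CP(=O)(OCC(F)(F)F)OCC(F)(F)F | starting material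
31 | methyl (2Z)-enoate: Cc–[(6R,7S)-cis-oxirane]–CH2–CH=CH–CO2Me | CCCCCC[C@H]1C=C([C@]2(C(=O)OCc3ccc(OC)cc3)C[C@@H]([C@@H]4O[C@@H]4C/C=C\C(=O)OC)C[C@]23CC(OC)OC3=O)C(=O)O1 | intermediate
32 | target | CCCCCC[C@H]1C=C([C@]2(C(=O)O)C[C@@H]([C@H](O)[C@@H]3CC=CC(=O)O3)C[C@]23C[C@@H](O)OC3=O)C(=O)O1 | target

**Step count and risks**

Total step count: 17. Longest linear sequence: 17 steps (from 1 and 2).

Steps most likely to fail:

1. Step 17. Under the olefination conditions the β,γ-epoxy aldehyde may undergo base-induced β-elimination (ring opening to the γ-hydroxy enal) before it is olefinated, Z-selectivity may erode, and in the acid stage external hydrolysis of the epoxide may compete with the 6-exo attack. Fallback, setting out from 29: treatment with the neutral stabilised ylide methyl (triphenylphosphoranylidene)acetate in CH2Cl2 at 0 °C should give the E-enoate F7 without exposing the aldehyde to a metal base. Triplet-sensitised E/Z photoisomerisation then establishes a photostationary mixture from which the Z isomer is separated and the E isomer re-irradiated. The fallback rejoins the route at 31, which is carried through the TFA/H2O stage of step 17 to 32.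

2. Step 6. Alcoholysis of an anhydride whose two carbonyls are both flanked by quaternary carbons may be slow and poorly enantiotopos-selective, and the sense of induction has to be established. Fallback, setting out from 11: DMAP-catalysed opening with 12 gives the racemic mono-PMB ester F5. Classical resolution by crystallisation with the 1-phenylethylamine enantiomer that precipitates 13 gives the 1-phenylethylammonium salt of the required enantiomer F6, and acidification returns the route to 13.

3. Step 4. The first alkylation is steered only by 1,3-induction from the CH2OTBDPS group, so facial discrimination may be poor, and SN2′ closure or intermolecular oligomerisation may compete. Fallback, setting out from 3: the same dianion annulation with 7 gives the 2-methylidene bicyclic diester F1, which has no Cc stereocentre. Selective hydroboration–oxidation of the 1,1-disubstituted alkene with 9-BBN gives the hydroxymethyl compound as both Cc epimers F2. Dess–Martin oxidation and DBU equilibration should enrich the aldehyde with the formyl group on the ester face F3, away from the cyclohexene methylene hydrogens, with the minor epimer recycled through the same equilibration. NaBH4 reduction gives the cis hydroxymethyl diester F4, and silylation with TBDPSCl/imidazole returns the route to 9.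

**Further compounds**

F1 | step 4 | meso di-tert-butyl 2-methylidene-2,3,3a,4,7,7a-hexahydro-1H-indene-3a,7a-dicarboxylate (cis ring fusion) | C1=CC[C@]2(C(=O)OC(C)(C)C)CC(=C)C[C@]2(C(=O)OC(C)(C)C)C1
F2 | step 4 | di-tert-butyl 2-(hydroxymethyl)-2,3,3a,4,7,7a-hexahydro-1H-indene-3a,7a-dicarboxylate, both Cc epimers | C1=CC[C@]2(C(=O)OC(C)(C)C)CC(CO)C[C@]2(C(=O)OC(C)(C)C)C1
F3 | step 4 | di-tert-butyl 2-formyl-2,3,3a,4,7,7a-hexahydro-1H-indene-3a,7a-dicarboxylate, formyl cis to both esters | C1=CC[C@]2(C(=O)OC(C)(C)C)C[C@@H](C=O)C[C@]2(C(=O)OC(C)(C)C)C1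
F4 | step 4 | di-tert-butyl 2-(hydroxymethyl)-2,3,3a,4,7,7a-hexahydro-1H-indene-3a,7a-dicarboxylate, hydroxymethyl cis to both esters | C1=CC[C@]2(C(=O)OC(C)(C)C)C[C@@H](CO)C[C@]2(C(=O)OC(C)(C)C)C1
F5 | step 6 | racemic mono-PMB ester (13 and its enantiomer) | C1=CC[C@]2(C(=O)OCc3ccc(OC)cc3)C[C@@H](CO[Si](c3ccccc3)(c3ccccc3)C(C)(C)C)C[C@]2(C(=O)O)C1.C1=CC[C@@]2(C(=O)OCc3ccc(OC)cc3)C[C@H](CO[Si](c3ccccc3)(c3ccccc3)C(C)(C)C)C[C@@]2(C(=O)O)C1
F6 | step 6 | 1-phenylethylammonium salt of 13 (the structure does not show the hand of the amine) | C1=CC[C@]2(C(=O)OCc3ccc(OC)cc3)C[C@@H](CO[Si](c3ccccc3)(c3ccccc3)C(C)(C)C)C[C@]2(C(=O)[O-])C1.CC([NH3+])c1ccccc1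
F7 | step 17 | methyl (2E)-enoate isomer of 31 | CCCCCC[C@H]1C=C([C@]2(C(=O)OCc3ccc(OC)cc3)C[C@@H]([C@@H]4O[C@@H]4C/C=C/C(=O)OC)C[C@]23CC(OC)OC3=O)C(=O)O1
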